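## The problem

The target 18 is a fully substituted cyclobutane. Its ring carbons are called Ca to Cd in ring order: Ca and Cc each carry a 3,4-dimethoxyphenyl group, Cb and Cd each carry the carbonyl of an N-acyl-5,6-dihydropyridin-2(1H)-one (head-to-tail pattern).

- **Configuration.** The two aryl groups are trans to each other and the two acyl groups are trans to each other, so each acyl group is cis to one neighbouring aryl group and trans to the other. The molecule has a centre of symmetry and is meso, so only relative configuration must be controlled.
- **Which centre controls which.** Once the aryl groups are trans, each ring face carries one of them. The configuration at Cb can therefore be steered only by the substituent across the ring on Cd, and the reverse.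
- **Fragile groups.** The two imides are acyl-transfer agents and Michael acceptors and must be made last. Cb and Cd are α to carbonyl groups and can epimerise through enols or enolates. The dimethoxyphenyl rings are electron-rich, which limits the choice of oxidants and electrophiles.
- **Enabling feature.** The unit Ca–Cd–Cc with trans aryl groups is C2–C1–C5 of a trans-2,5-diarylcyclopent-3-ene. Its alkene carbons C3 and C4 can become Cb and the exocyclic carbonyl carbon on Cb if one ring bond is shifted. With trans aryl groups C1 is not a stereocentre, so the five-membered precursor holds a single stereochemical element, the like relation of C2 and C5.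

## Retrosynthesis

**18 to 14 and 15.** The two imide N–C(O) bonds are cut first. Growing the lactam rings on simpler amides would add steps, whereas this cut uses the commercial lactam 15 intact and confines the sensitive groups to the last step. Diacid 14 is centrosymmetric and carries only robust functions. The forward reaction is a twofold N-acylation through acid chloride 16 and lithium lactamide 17, and it must not epimerise Cb or Cd.

**14 to 12.** No skeletal bond is cut; both carboxyl carbons are traced back to dimethoxymethyl carbons by way of dialdehyde 13. Having the same masked aldehyde on Cb and Cd makes 12 meso and lets one operation serve both arms. The forward sequence needs acetal hydrolysis that outruns enolisation and an oxidant that spares the arenes.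

**12 to 11 (key disconnection).** The ring bond Cb–Cc is cut and Cc is reconnected to the exocyclic acetal carbon on Cb, which gives cyclopentene 11. The neighbouring two-bond cut into two cinnamate halves depends on crystal packing for head-to-tail control. The one-bond shift instead passes on a trans-diaryl relation that is already in place. Precursor 11 is unstrained and has one stereochemical element instead of four stereocentres. The forward reaction must bring the iodane to the face anti to the C1 substituent and must move a benzylic ring carbon, not an aryl group.

**11 to 9.** The C1 acetal is traced back through aldehyde 10 to nitrile 9; no skeletal bond is cut. The acetal is preferred to an ester or nitrile as spectator for three reasons: it is bulkier (the only facial bias in the key step), it cannot enolise, and it is the very group the key step creates.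

**9 to 8.** The C1–CO2Me bond is cut (retro-dealkoxycarbonylation). The extra ester in 8 is the activating group needed to build C1. Because C1 in 9 is not stereogenic, its removal raises no stereochemical question.

**8 to 7.** The C3=C4 bond is cut (retro-metathesis). Only the like diene 7 can close to the trans-2,5-diaryl ring, so the ring configuration is decided in the open chain.

**7 to 4 and 5.** Both bonds from C1 to the benzylic carbons are cut, leading to two molecules of carbonate 4 and methyl cyanoacetate 5. One enantiomer of an iridium catalyst sets the same sense at both benzylic carbons and so delivers the like isomer. Cyanoacetate is preferred to malonate because the rod-shaped nitrile relieves the congestion at a quaternary carbon placed between two tertiary benzylic carbons.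

**4 to 1.** The carbonate C–O bond is cut to alcohol 3, which comes from acid 1 by reduction through mixed anhydride 2. All aryl carbons of the target thus come from 1.

## Roads not taken

**Alternative 1:** The cut is the same pair of imide C–N bonds, but on a ring that has no aryl groups yet. All four ring substituents are carboxyl carbons of the cis,trans,cis dianhydride A2. In the forward key step two equivalents of lithium lactamide 17 open both anhydride rings at the carbonyls on Cb and Cd and give bis-imide diacid A1. The carboxyl groups on Ca and Cc would then be replaced by aryl groups through decarboxylative arylation.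
- Merits: A2 supplies the four-membered ring with the correct cis,trans,cis pattern as an article of commerce, anhydride opening needs no activation, and A1 is one step away.
- Weak points: after the first opening the second anhydride offers two different carbonyls, and nothing directs the amide to the one that gives the 1,3- and not the 1,2-bis-imide. The fragile imides are made first and must survive two radical or organometallic C–C couplings. Those couplings pass through trigonal Ca and Cc, each flanked by one cis and one trans acyl group, so the trans relation of the aryl groups is not controlled.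
- Comparison: this road is clearly shorter and gets its ring for nothing, which the chosen plan cannot match. The chosen plan sets against it that the aryl-bearing centres are fixed early under catalyst control and that the imides appear only in the last step.

**Alternative 2:** The cut removes four C–C bonds of each arene. The rings on Ca and Cc are grown from the ethynyl groups of diyne diol A4 and diene A5. The forward key step is a [4+2] cycloaddition under low-valent cobalt–bisphosphine catalysis (generated with a metallic reductant and a Lewis acid) to bis(cyclohexa-1,4-diene) A3. Dehydrogenation to the arenes, oxidation of both hydroxymethyl groups and imide formation would follow.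
- Merits: the cycloaddition is neutral and has no regiochemical question with the symmetrical diene A5. Cb and Cd carry non-enolisable hydroxymethyl groups until late, so the ring stereocentres are safer than in the chosen plan, which passes through aldehydes. This is a real advantage.
- Weak points: A4 is itself a cyclobutane with all four stereocentres of the target, so the central problem is only moved back. A ring available in 1 is rebuilt atom by atom, and aromatisation plus two alcohol oxidations are added.
- Comparison: this road is longer and leaves open how the cyclobutane arises. It would be the better one only if variation of the arenes were the aim.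

**Alternative 3:** The cut is the two aryl–ring bonds at Ca and Cc. In the forward key step, trans bis-amide A7 and aryl iodide A8 react under palladium carboxylate catalysis with a silver salt as iodide scavenger. Each quinolin-8-yl amide directs arylation of a methylene C–H bond cis to itself, which gives A6 with the target configuration.
- Merits: the reaction class is well established for cyclobutane carboxamides. Cis delivery by each amide sets all four stereocentres, and A7 is two steps from commercial material.
- Weak points: a second arylation by the same amide (cis-diaryl product) competes. Stoichiometric silver is used. The two hindered auxiliary amides must then be cleaved to the acids without epimerising Cb and Cd, which usually needs N-activation and strong nucleophiles.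
- Comparison: in step count and precedent this road is better than the chosen plan. The chosen plan sets against it only freedom from auxiliaries and silver, aryl groups taken from a commodity cinnamic acid, and a new ring contraction whose stereochemical outcome follows from one facial choice.

Key step: step 8

Assumption: 18 is meso, so the absolute sense induced by the iridium catalyst is immaterial and only the like relation of the two benzylic centres counts. Intermediates 6 to 11 are drawn in one enantiomeric series; the antipodal ligand would give their mirror images and the same 18.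

## Route

Step 1
Reactants: 1 (E)-3-(3,4-dimethoxyphenyl)acrylic acid
Product: 3 (E)-3-(3,4-dimethoxyphenyl)prop-2-en-1-ol, via ethyl carbonic mixed anhydride 2 (not isolated)
Conditions: ClCO2Et, Et3N, THF, −10 °C; then NaBH4, THF/H2O, 0 °C
Reagents that add atoms: none
Why: Reduction of a carboxylic acid through its mixed carbonic anhydride; borohydride attacks the activated acyl carbon 1,2 and leaves the E-styrenyl double bond in place.

Step 2
Reactants: 3 (E)-3-(3,4-dimethoxyphenyl)prop-2-en-1-ol
Product: 4 (E)-3-(3,4-dimethoxyphenyl)allyl methyl carbonate
Conditions: ClCO2Me, pyridine, CH2Cl2, 0 °C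
Reagents that add atoms: methyl chloroformate, COC(=O)Cl
Why: O-Acylation of a primary allylic alcohol with a chloroformate; the methyl carbonate is the usual ionisable group for iridium allyl chemistry and releases methoxide as internal base.

Step 3
Reactants: 4 (E)-3-(3,4-dimethoxyphenyl)allyl methyl carbonate (2.3 equiv); 5 methyl cyanoacetate
Product: 7 methyl (3R)-2-cyano-3-(3,4-dimethoxyphenyl)-2-[(1R)-1-(3,4-dimethoxyphenyl)prop-2-en-1-yl]pent-4-enoate, via mono-allylated cyanoacetate 6 (not isolated)
Conditions: [Ir(cod)Cl]2 (4 mol%), (Ra)-binaphthol-derived N,N-bis[(R)-1-phenylethyl]phosphoramidite (8 mol%), 1,5,7-triazabicyclo[4.4.0]dec-5-ene (10 mol%), THF, rt to 50 °C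
Reagents that add atoms: none
Why: Iridium-catalysed branch-selective allylic alkylation, run twice on the same carbon acid: the cyclometalated iridium–phosphoramidite complex ionises 4 and the stabilised carbanion attacks the aryl-bearing allyl terminus. The same catalyst enantiomer sets the same sense at both benzylic carbons and so gives the like diastereomer, in which the central carbon is not stereogenic. Cyanoacetate is used because its slim nitrile should let the second, quaternary-forming alkylation proceed.

Step 4
Reactants: 7 methyl (3R)-2-cyano-3-(3,4-dimethoxyphenyl)-2-[(1R)-1-(3,4-dimethoxyphenyl)prop-2-en-1-yl]pent-4-enoate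
Product: 8 methyl (2R,5R)-1-cyano-2,5-bis(3,4-dimethoxyphenyl)cyclopent-3-ene-1-carboxylate
Conditions: second-generation Grubbs catalyst (H2IMes)(PCy3)Cl2Ru=CHPh (5 mol%), CH2Cl2, 40 °C
Reagents that add atoms: none
Why: Ring-closing metathesis of a 1,6-diene to a cyclopentene, helped by the gem-disubstituent effect of the quaternary carbon. The like diene can give only the trans-2,5-diaryl ring, and any unlike diene would show up as the separable cis isomer.

Step 5
Reactants: 8 methyl (2R,5R)-1-cyano-2,5-bis(3,4-dimethoxyphenyl)cyclopent-3-ene-1-carboxylate
Product: 9 (2S,5S)-2,5-bis(3,4-dimethoxyphenyl)cyclopent-3-ene-1-carbonitrile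
Conditions: LiCl, H2O, DMSO, 140 °C
Reagents that add atoms: none
Why: Krapcho dealkoxycarbonylation: chloride demethylates the ester, the carboxylate loses CO2, and water protonates the nitrile-stabilised carbanion. C1 lies between two identically configured carbons and is not a stereocentre, so the face of protonation is irrelevant; the descriptors change from R to S only because the priorities change.

Step 6
Reactants: 9 (2S,5S)-2,5-bis(3,4-dimethoxyphenyl)cyclopent-3-ene-1-carbonitrile
Product: 10 (2S,5S)-2,5-bis(3,4-dimethoxyphenyl)cyclopent-3-ene-1-carbaldehyde
Conditions: (i-Bu)2AlH (1.3 equiv), CH2Cl2, −78 °C; then 1 M HCl, 0 °C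
Reagents that add atoms: water, O
Why: Partial reduction of a nitrile to the N-aluminoimine, which is hydrolysed to the aldehyde on acidic work-up. Enolisation of 10 is harmless because C1 is not stereogenic.

Step 7
Reactants: 10 (2S,5S)-2,5-bis(3,4-dimethoxyphenyl)cyclopent-3-ene-1-carbaldehyde
Product: 11 (3S,5S)-4-(dimethoxymethyl)-3,5-bis(3,4-dimethoxyphenyl)cyclopent-1-ene
Conditions: HC(OMe)3, MeOH, TsOH·H2O (cat.), rt
Reagents that add atoms: trimethyl orthoformate, COC(OC)OC; methanol, CO
Why: Acid-catalysed acetalisation driven by the orthoformate. It installs a bulky, non-enolisable, oxidant-stable group at C1 of the same kind the key step will create at the other carbon.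

Step 8
Reactants: 11 (3S,5S)-4-(dimethoxymethyl)-3,5-bis(3,4-dimethoxyphenyl)cyclopent-1-ene
Product: 12 (1α,2α,3β,4β)-1,3-bis(dimethoxymethyl)-2,4-bis(3,4-dimethoxyphenyl)cyclobutane
Conditions: PhI(OH)OTs (1.2 equiv), MeOH/HC(OMe)3 (5:1), 0 °C to rt
Reagents that add atoms: methanol, CO
Why: Proposed new method: PhI(OH)OTs should add to the C3=C4 bond of 11 on the face anti to the C1 dimethoxymethyl group, and methanol should open the iodonium ion from the other face at either alkene carbon to give a trans-2-methoxycyclopentyl(phenyl)iodane. With C–I pseudo-equatorial, the ring bond from the methoxy-bearing carbon to its benzylic neighbour is antiperiplanar to C–I, so this benzylic carbon shifts to the iodine-bearing carbon (the future Cb) as PhI leaves, pushed by the methoxy lone pair; the extruded carbon becomes an oxocarbenium ion that methanol, kept dry by HC(OMe)3, traps as the second dimethyl acetal. The closest known reaction type is the oxidative ring contraction of cyclohexenes and 1,2-dihydronaphthalenes to ring-contracted acetals with PhI(OH)OTs or Tl(NO3)3 in methanol; a cyclopentene-to-cyclobutane contraction of this kind is not known, and the departure of PhI together with the oxocarbenium ion formed must pay for the added strain. The cyclobutane closes by a suprafacial 1,2-alkyl shift of semipinacol type (a ring contraction, not an exo or endo cyclisation), with inversion at the iodine-bearing carbon and retention at the migrating carbon. Cb is set by the face of iodane attack, since inversion leaves the extruded acetal carbon on the face that iodine occupied; Cd, not stereogenic in 11, becomes a stereocentre whose acetal is trans to that on Cb only after anti attack; Ca and Cc are carried over, and both regiochemistries of methanol opening converge on the same meso product 12. The step needs anti facial selectivity, for which the C1 acetal is the only bias (each face carries one allylic aryl ring): in the envelope that keeps this bulky group pseudo-equatorial, the aryl ring cis to it is pseudo-axial and shields its own face. It also needs migration of the electron-rich benzylic ring carbon in preference to the acetal-bearing C1, to aryl participation and to solvolysis to 1,2-dimethoxy products, which the methoxy push, the inductively deactivated C1 and the all-pseudo-equatorial arrangement of OMe, I and the flanking aryl group should favour.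

Step 9
Reactants: 12 (1α,2α,3β,4β)-1,3-bis(dimethoxymethyl)-2,4-bis(3,4-dimethoxyphenyl)cyclobutane
Product: 14 (1α,2α,3β,4β)-2,4-bis(3,4-dimethoxyphenyl)cyclobutane-1,3-dicarboxylic acid, via cyclobutane-1,3-dicarbaldehyde 13 (not isolated)
Conditions: 1 M HCl, THF, 0 °C, brief; then NaClO2, NaH2PO4, 2-methyl-2-butene, t-BuOH/H2O, 0 °C to rt
Reagents that add atoms: water, O; sodium chlorite, [Na+].[O-]Cl=O
Why: Hydrolysis of a dimethyl acetal is much faster than acid-catalysed enolisation of the aldehyde it releases, so brief cold exposure should leave Cb and Cd untouched. Pinnick oxidation of the crude dialdehyde, with 2-methyl-2-butene to take up HOCl, spares the electron-rich rings and gives the centrosymmetric diacid.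

Step 10
Reactants: 14 (1α,2α,3β,4β)-2,4-bis(3,4-dimethoxyphenyl)cyclobutane-1,3-dicarboxylic acid; 15 5,6-dihydropyridin-2(1H)-one (2.1 equiv)
Product: 18 1,1'-{[(1α,2α,3β,4β)-2,4-bis(3,4-dimethoxyphenyl)cyclobutane-1,3-diyl]dicarbonyl}bis(5,6-dihydropyridin-2(1H)-one), via bis(acid chloride) 16 (not isolated), via lithium lactamide 17 (not isolated)
Conditions: (COCl)2, DMF (cat.), CH2Cl2, 0 °C to rt, evaporate; 15, LiN(SiMe3)2, THF, −78 °C, added to 16 in THF, −78 to −20 °C; aq. NH4Cl
Reagents that add atoms: none
Why: Acid chloride formation followed by N-acylation of a lithium lactamide, the standard route to N-acyl lactams. Low temperature, no excess base and addition of the amide to the acid chloride guard the α-stereocentres and the Michael-acceptor lactam.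

## Compound list

1 | (E)-3-(3,4-dimethoxyphenyl)acrylic acid | COc1ccc(/C=C/C(=O)O)cc1OC | starting material
2 | (E)-3-(3,4-dimethoxyphenyl)acrylic ethyl carbonic anhydride | CCOC(=O)OC(=O)/C=C/c1ccc(OC)c(OC)c1 | intermediate
3 | (E)-3-(3,4-dimethoxyphenyl)prop-2-en-1-ol | COc1ccc(/C=C/CO)cc1OC | intermediate
4 | (E)-3-(3,4-dimethoxyphenyl)allyl methyl carbonate | COC(=O)OC/C=C/c1ccc(OC)c(OC)c1 | intermediate
5 | methyl cyanoacetate | N#CCC(=O)OC | starting material
6 | methyl (3S)-2-cyano-3-(3,4-dimethoxyphenyl)pent-4-enoate (C2 epimers) | N#CC(C(=O)OC)[C@@H](c1ccc(OC)c(OC)c1)C=C | intermediate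
7 | methyl (3R)-2-cyano-3-(3,4-dimethoxyphenyl)-2-[(1R)-1-(3,4-dimethoxyphenyl)prop-2-en-1-yl]pent-4-enoate | N#CC(C(=O)OC)([C@@H](c1ccc(OC)c(OC)c1)C=C)[C@@H](c1ccc(OC)c(OC)c1)C=C | intermediate
8 | methyl (2R,5R)-1-cyano-2,5-bis(3,4-dimethoxyphenyl)cyclopent-3-ene-1-carboxylate (trans-diaryl) | N#CC1(C(=O)OC)[C@@H](c2ccc(OC)c(OC)c2)C=C[C@@H]1c1ccc(OC)c(OC)c1 | intermediate
9 | (2S,5S)-2,5-bis(3,4-dimethoxyphenyl)cyclopent-3-ene-1-carbonitrile (trans-diaryl) | N#CC1[C@@H](c2ccc(OC)c(OC)c2)C=C[C@@H]1c1ccc(OC)c(OC)c1 | intermediate
10 | (2S,5S)-2,5-bis(3,4-dimethoxyphenyl)cyclopent-3-ene-1-carbaldehyde | O=CC1[C@@H](c2ccc(OC)c(OC)c2)C=C[C@@H]1c1ccc(OC)c(OC)c1 | intermediate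
11 | (3S,5S)-4-(dimethoxymethyl)-3,5-bis(3,4-dimethoxyphenyl)cyclopent-1-ene (trans-diaryl) | COC(OC)C1[C@@H](c2ccc(OC)c(OC)c2)C=C[C@@H]1c1ccc(OC)c(OC)c1 | intermediate
12 | (1α,2α,3β,4β)-1,3-bis(dimethoxymethyl)-2,4-bis(3,4-dimethoxyphenyl)cyclobutane (meso) | COc1ccc([C@H]2[C@H](C(OC)OC)[C@H](c3ccc(OC)c(OC)c3)[C@H]2C(OC)OC)cc1OC | intermediate
13 | (1α,2α,3β,4β)-2,4-bis(3,4-dimethoxyphenyl)cyclobutane-1,3-dicarbaldehyde | COc1ccc([C@H]2[C@H](C=O)[C@H](c3ccc(OC)c(OC)c3)[C@H]2C=O)cc1OC | intermediate
14 | (1α,2α,3β,4β)-2,4-bis(3,4-dimethoxyphenyl)cyclobutane-1,3-dicarboxylic acid | COc1ccc([C@H]2[C@H](C(=O)O)[C@H](c3ccc(OC)c(OC)c3)[C@H]2C(=O)O)cc1OC | intermediate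
15 | 5,6-dihydropyridin-2(1H)-one | O=C1C=CCCN1 | starting material
16 | (1α,2α,3β,4β)-2,4-bis(3,4-dimethoxyphenyl)cyclobutane-1,3-dicarbonyl dichloride | COc1ccc([C@H]2[C@H](C(=O)Cl)[C@H](c3ccc(OC)c(OC)c3)[C@H]2C(=O)Cl)cc1OC | intermediate
17 | lithium salt of 5,6-dihydropyridin-2(1H)-one (N-lithio) | [Li]N1CCC=CC1=O | intermediate
18 | 1,1'-{[(1α,2α,3β,4β)-2,4-bis(3,4-dimethoxyphenyl)cyclobutane-1,3-diyl]dicarbonyl}bis(5,6-dihydropyridin-2(1H)-one) | COc1ccc([C@H]2[C@H](C(=O)N3CCC=CC3=O)[C@H](c3ccc(OC)c(OC)c3)[C@H]2C(=O)N2CCC=CC2=O)cc1OC | target

## Step count and risks

Total: 10 steps. Longest linear sequence: 10 steps (1 to 18); 5 and 15 are bought.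

**Step 8 (key step, new method).**
- What may go wrong: the alkyl iodane may collapse by solvolysis to 1,2-dimethoxy products or by participation of a dimethoxyphenyl ring instead of by ring-bond migration, because contraction from five to four raises strain, unlike the known six-to-five cases. Poor facial selectivity would give the cis-1,3 diastereomer. The electron-rich rings may be attacked by the iodane.
- Fallback (known chemistry): set out from 1. Irradiation of crystalline 1 gives diacid 14 directly by topochemical [2+2] photodimerisation, provided the crystal packs head-to-tail with parallel double bonds at close contact. The route is rejoined at 14 and no new compound is made. This is shorter than the main route but depends on crystal packing and would not extend to unsymmetrical analogues.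

**Step 3 (double allylation).**
- What may go wrong: the second alkylation joins a tertiary carbanion to the substituted allyl terminus and creates a quaternary carbon between two tertiary benzylic carbons. It may stall at 6 or switch to attack at the unsubstituted terminus. Loss of catalyst control would appear as the unlike diene.
- Fallback: set out from 4 and build both benzylic bonds on carbons that never become quaternary. Iridium-catalysed allylation of dimethyl malonate with 4 (same catalyst) gives dimethyl 2-[(1S)-1-(3,4-dimethoxyphenyl)prop-2-en-1-yl]malonate F1. Dealkoxycarbonylation (LiCl, wet DMSO) gives methyl (3R)-3-(3,4-dimethoxyphenyl)pent-4-enoate F2. LiN(i-Pr)2 and Me3SiCl give its trimethylsilyl ketene acetal F3. A second iridium-catalysed allylation of F3 with 4 (same ligand enantiomer) gives methyl (3S)-3-(3,4-dimethoxyphenyl)-2-[(1S)-1-(3,4-dimethoxyphenyl)prop-2-en-1-yl]pent-4-enoate F4, whose central carbon is not stereogenic, so the usual diastereoselectivity question of ester-enolate allylation does not arise. Ring-closing metathesis with (H2IMes)(PCy3)Cl2Ru=CHPh gives methyl (2S,5S)-2,5-bis(3,4-dimethoxyphenyl)cyclopent-3-ene-1-carboxylate F5. (i-Bu)2AlH at −78 °C reduces F5 to aldehyde 10, where the route is rejoined.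

**Step 10 (twofold N-acylation).**
- What may go wrong: a weakly nucleophilic, base-sensitive lactam must be acylated twice at hindered acyl carbons. The second acylation may be incomplete, Cb and Cd may epimerise through ketene or imide-enolate formation, and the lactamide may add in conjugate fashion to the unsaturated lactam.
- Fallback: set out from 14 and build the lactam rings after the C–N bonds. Amide coupling of 14 with but-3-en-1-amine (carbodiimide activation) gives N1,N3-di(but-3-en-1-yl)-2,4-bis(3,4-dimethoxyphenyl)cyclobutane-1,3-dicarboxamide F6. N-Acylation of both amides with acryloyl chloride after deprotonation with LiN(SiMe3)2 gives the bis(N-acryloyl) imide F7. Twofold ring-closing metathesis with (H2IMes)(PCy3)Cl2Ru=CHPh closes both dihydropyridinone rings and gives 18.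

## Further compounds

F0 | step 8 | none | none
F1 | step 3 | dimethyl 2-[(1S)-1-(3,4-dimethoxyphenyl)prop-2-en-1-yl]malonate | COC(=O)C(C(=O)OC)[C@@H](c1ccc(OC)c(OC)c1)C=C
F2 | step 3 | methyl (3R)-3-(3,4-dimethoxyphenyl)pent-4-enoate | COC(=O)C[C@@H](c1ccc(OC)c(OC)c1)C=C
F3 | step 3 | {[(3S)-3-(3,4-dimethoxyphenyl)-1-methoxypenta-1,4-dien-1-yl]oxy}trimethylsilane (E/Z not specified) | COC(O[Si](C)(C)C)=C[C@@H](c1ccc(OC)c(OC)c1)C=C
F4 | step 3 | methyl (3S)-3-(3,4-dimethoxyphenyl)-2-[(1S)-1-(3,4-dimethoxyphenyl)prop-2-en-1-yl]pent-4-enoate | COC(=O)C([C@@H](c1ccc(OC)c(OC)c1)C=C)[C@@H](c1ccc(OC)c(OC)c1)C=C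
F5 | step 3 | methyl (2S,5S)-2,5-bis(3,4-dimethoxyphenyl)cyclopent-3-ene-1-carboxylate | COC(=O)C1[C@@H](c2ccc(OC)c(OC)c2)C=C[C@@H]1c1ccc(OC)c(OC)c1
F6 | step 10 | (1α,2α,3β,4β)-N1,N3-di(but-3-en-1-yl)-2,4-bis(3,4-dimethoxyphenyl)cyclobutane-1,3-dicarboxamide | COc1ccc([C@H]2[C@H](C(=O)NCCC=C)[C@H](c3ccc(OC)c(OC)c3)[C@H]2C(=O)NCCC=C)cc1OC
F7 | step 10 | (1α,2α,3β,4β)-N1,N3-diacryloyl-N1,N3-di(but-3-en-1-yl)-2,4-bis(3,4-dimethoxyphenyl)cyclobutane-1,3-dicarboxamide | COc1ccc([C@H]2[C@H](C(=O)N(CCC=C)C(=O)C=C)[C@H](c3ccc(OC)c(OC)c3)[C@H]2C(=O)N(CCC=C)C(=O)C=C)cc1OC
A1 | alternative 1 | (1α,2α,3β,4β)-2,4-bis(6-oxo-3,6-dihydropyridine-1(2H)-carbonyl)cyclobutane-1,3-dicarboxylic acid | OC(=O)[C@H]2[C@H](C(=O)N3CCC=CC3=O)[C@H](C(=O)O)[C@H]2C(=O)N2CCC=CC2=O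
A2 | alternative 1 | cis,trans,cis-cyclobutane-1,2,3,4-tetracarboxylic 1,2:3,4-dianhydride | O=C1OC(=O)[C@H]2[C@@H]1[C@@H]1C(=O)OC(=O)[C@@H]12
A3 | alternative 2 | [(1α,2α,3β,4β)-2,4-bis(4,5-dimethoxycyclohexa-1,4-dien-1-yl)cyclobutane-1,3-diyl]dimethanol | COC1=C(OC)CC(=CC1)[C@H]2[C@H](CO)[C@H](C3=CCC(OC)=C(OC)C3)[C@H]2CO
A4 | alternative 2 | [(1α,2α,3β,4β)-2,4-diethynylcyclobutane-1,3-diyl]dimethanol | C#C[C@H]1[C@H](CO)[C@H](C#C)[C@H]1CO
A5 | alternative 2 | 2,3-dimethoxybuta-1,3-diene | C=C(OC)C(=C)OC
A6 | alternative 3 | (1α,2α,3β,4β)-2,4-bis(3,4-dimethoxyphenyl)-N1,N3-di(quinolin-8-yl)cyclobutane-1,3-dicarboxamide | COc1ccc([C@H]2[C@H](C(=O)Nc3cccc4cccnc34)[C@H](c3ccc(OC)c(OC)c3)[C@H]2C(=O)Nc2cccc3cccnc23)cc1OC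
A7 | alternative 3 | trans-N1,N3-di(quinolin-8-yl)cyclobutane-1,3-dicarboxamide | O=C(Nc1cccc2cccnc12)[C@H]1C[C@@H](C1)C(=O)Nc1cccc2cccnc12
A8 | alternative 3 | 4-iodo-1,2-dimethoxybenzene | COc1ccc(I)cc1OC
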